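Which flask ends with more product: north-east, with everything in at the start and stopped early, or east, fed for twice as long?

| flask | substrate | precatalyst | remark | time |
|---|---|---|---|---|
| Sunday's | 11 mM (fed, over 80 min) | 0.0067 mol% | run made earlier |  |
| Thursday's | 11 mM (fed, over 80 min) | 0.015 mol% | run made earlier |  |
| Tuesday's | 5.5 mM (fed, over 80 min) | 0.01 mol% | run made earlier |  |
| north-east | 11 mM | 0.01 mol% | everything together at the start | 40 min |
| east | 11 mM (fed, over 80 min) | 0.01 mol% |  | 80 min |

| run | time / min | product / % | substrate / % |
|---|---|---|---|
| Sunday's | 8.00 | 0.4 | 10.0 |
| Sunday's | 20.0 | 3.7 | 21.0 |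
| Sunday's | 40.0 | 12.3 | 37.4 |
| Sunday's | 90.0 | 45.6 | 54.6 |
| Thursday's | 25.0 | 9.8 | 21.0 |
| Thursday's | 50.0 | 34.1 | 28.3 |
| Thursday's | 80.0 | 64.8 | 35.5 |
| Thursday's | 90.0 | 73.1 | 26.4 |
| Tuesday's | 8.00 | 0.7 | 9.5 |
| Tuesday's | 20.0 | 3.6 | 22.9 |
| Tuesday's | 40.0 | 12.6 | 37.8 |
| Tuesday's | 90.0 | 47.1 | 52.3 |

(scatter of a reading: 0.5 percentage points)

- which one finishes higher in amount of product, in percent of the substrate charged ("neither" within 2 percentage points) (north-east / east / neither)
- amount of product at the end, in percent of the substrate charged, north-east
- amount of product at the end, in percent of the substrate charged, east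

- the numbers in the tables scatter with a standard deviation of 0.5 percentage points
- percentages count the whole charge, also what has not yet gone in

Fed and batch flasks can be compared through one quantity. Sunday's run up to 40.0 min reads 0.587 of what I call exposure, the sum over the readings of product gained divided by substrate present, both as fractions of the charge. With everything in from the start, exposure is simply ln(1/fraction left).

North-east has 1.49 times Sunday's precatalyst on the same charge, and you read it at the same time. Now take two extremes.

Pseudo-first-order, where exposure follows the catalyst:

exposure = 0.877, product = 0.584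

Zero order in substrate, where product gained follows the catalyst:

product = 0.184, exposure = 0.203

The real flask lies between them, and Tuesday's run says where. It tracks Sunday's on half the charge, although Sunday's holds 1.34 times its catalyst concentration. So exposure falls as substrate level to a power:

m = 0.422

Here 0 is the first extreme and 1 the second. Going that far between them in logarithms:

exposure = 0.473, product = 0.377

North-east holds more substrate than those runs, so I expect a larger m and take 0.377 as an upper figure. East has the same feed as Sunday's and Thursday's runs, with a loading between theirs. Thursday's reads 64.8 % at 80 min, and a straight line between Sunday's last two readings gives my estimate of 38.9 % for that time. Going between these two in logarithms of the loading gives 50.2 % for east, so I expect east higher than north-east.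

The forecast says east, with 43 % for north-east and 51 % for east, and it reasons: “North-east starts at full 11 mM, nearer saturation, and has only 40 min”. Its north-east figure is higher than mine.

North-east gave 32.7 % and east 52.0 %, so east finished higher.

    substrate + enzyme → product + enzyme, rate k1*[substrate]*[enzyme]/(1 + ([substrate]/Km1) + ([product]/Kp1)) (4.11 mM, 12.8 mM, k = 1180 M⁻¹ s⁻¹)
    enzyme → spent catalyst A (k = 1.00 × 10⁻⁴ s⁻¹)
    2 enzyme → spent catalyst B (k = 19.6 M⁻¹ s⁻¹)
    precatalyst → enzyme (k = 6.08 × 10⁻⁴ s⁻¹)

The substrate constant in the rate law, 4.11 mM, lies below the charge of 11 mM. North-east's exposure was 0.397, which is 0.452 of the pseudo-first-order value. For the same flask with 0.006 mol% of precatalyst, scale that exposure to 0.238, which means product 0.212; that flask gave 20.6 %.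

(The data are calculated for an exercise; the scatter is artificial.)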